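## Retrosynthetic overview
1. Target **13** ← removal of two MOM groups from (2S)-flavanone **12**.
2. **12** ← catalytic, enantio- and regioselective 6-endo oxa-Michael closure of the 2',6'-dihydroxychalcone **10**. This forms the C ring last and sets the only stereocentre.
3. **10** ← Claisen–Schmidt condensation of ketone **9** (A ring, prenyl already in place) with aldehyde **5** (B ring, pyran already fused).
4. **9** ← C-prenylation of mono-MOM phloroacetophenone **7**; **5** ← prenal annulation of 2,4-dihydroxybenzaldehyde **1**, then MOM protection. Ring order: pyran (in **5**), then chalcone, then C ring.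

Assumptions:
- Heating **1** with prenal in pyridine gives the linear 6,7-fused chromene **3** as the major regioisomer, separable from the angular one.
- Catalyst **11** is prepared beforehand from commercial tert-leucine (amide coupling with 3,5-bis(CF3)aniline, then iminophosphorane formation) and is treated as a starting material. The enantiomer used is the one that delivers the (S)-flavanone.

## Route

**Step 1**
Reactants: **1** (2,4-dihydroxybenzaldehyde), **2** (3-methylbut-2-enal, prenal)
Product: **3** (7-hydroxy-2,2-dimethyl-2H-chromene-6-carbaldehyde)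
Conditions: **2** (1.5 equiv), pyridine, 125 °C, sealed tube, 16 h
Reagents that add atoms: none (prenal is reactant **2**)
Why: Phenol–enal condensation followed by 6π-oxaelectrocyclisation (2H-chromene synthesis) occurs at C5, ortho to the 4-OH. C3 is disfavoured because it lies next to the aldehyde-chelated 2-OH.

**Step 2**
Reactants: **3**, **4** (chloromethyl methyl ether, MOMCl)
Product: **5** (7-(methoxymethoxy)-2,2-dimethyl-2H-chromene-6-carbaldehyde)
Conditions: MOMCl (1.5 equiv), DIPEA (2 equiv), CH2Cl2, 0 °C → rt, 6 h
Reagents that add atoms: MOMCl, ClCOC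
Why: Phenol O-alkylation (MOM protection) stops the B-ring OH from forming hemiketals or competing in the later cyclisation.

**Step 3**
Reactants: **6** (2,4,6-trihydroxyacetophenone), **4** (MOMCl)
Product: **7** (2',6'-dihydroxy-4'-(methoxymethoxy)acetophenone)
Conditions: MOMCl (1.0 equiv), K2CO3 (1.2 equiv), acetone, 0 °C → rt, 8 h
Reagents that add atoms: MOMCl, ClCOC
Why: The 4-OH is the most acidic and is not chelated to the carbonyl, so it is alkylated selectively. The 2,6-OH pair stays free, and the product is symmetric.

**Step 4**
Reactants: **7**, **8** (prenyl bromide)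
Product: **9** (1-[2,6-dihydroxy-4-(methoxymethoxy)-3-(3-methylbut-2-en-1-yl)phenyl]ethan-1-one)
Conditions: prenyl bromide (1.0 equiv), KOH (2 equiv), MeOH/H2O 3:1, 0 °C → rt, 4 h
Reagents that add atoms: prenyl bromide, CC(C)=CCBr
Why: Phenoxide ortho-C-alkylation in protic medium. C3' and C5' of **7** are equivalent because it is symmetric, so only one mono-C-prenyl regioisomer forms.

**Step 5**
Reactants: **5**, **9**
Product: **10** ((E)-chalcone: 2',6'-dihydroxy-4'-MOMO-3'-prenyl on the A ring, 2-MOMO-4,5-(2,2-dimethylpyrano) on the B ring)
Conditions: KOH (5 equiv), EtOH/H2O, 0 °C → rt, 24 h; quench with AcOH at 0 °C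
Reagents that add atoms: none (loses H2O)
Why: Claisen–Schmidt (aldol) condensation. The E-enone is the thermodynamic product, and the mild acid quench avoids uncontrolled racemic cyclisation.

**Step 6**
Reactants: **10**, **11** (catalyst: bifunctional iminophosphorane, tert-leucine-derived amide, tris(4-methoxyphenyl)iminophosphorane)
Product: **12** ((2S)-5-hydroxy-7-MOMO-6-prenyl-flavanone bearing the 2'-MOMO-4',5'-dimethylchromene B ring)
Conditions: **11** (10 mol %, enantiomer giving 2S), toluene (0.02 M), –20 °C, 48 h; AcOH quench, short silica plug
Reagents that add atoms: none (isomerisation; **11** is catalytic)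
Why: Proposed new method: the superbasic iminophosphorane should deprotonate the more acidic, unhindered 6'-OH, while the prenyl-flanked 2'-OH stays H-bonded to the C=O and holds the enone with Cβ over the 6'-O⁻. The protonated catalyst's amide N–H then binds the carbonyl/phenoxide in a chiral ion pair and directs a 6-endo-trig oxa-Michael closure that sets C2 as (S) and leaves the 5-OH free. The closest known reactions are iminophosphorane- and cinchona-thiourea-catalysed oxa-Michael cyclisations of 2'-hydroxychalcones. The new element is catalyst discrimination between two non-equivalent ortho-OH groups on a fully elaborated chalcone, so that the 6-prenyl rather than the 8-prenyl flavanone forms.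

**Step 7**
Reactants: **12**
Product: **13** (target)
Conditions: p-TsOH·H2O (1 equiv), MeOH/CH2Cl2 1:1, 35 °C, 6 h
Reagents that add atoms: none (MeOH traps the oxocarbenium as dimethoxymethane; only H is added to the product)
Why: Acid-catalysed cleavage of the two aryl MOM acetals. The mild conditions and the chelated 5-OH leave the benzylic C2–O bond, the chromene and the prenyl group intact, so C2 is not scrambled.

## Compound list
1 | 2,4-dihydroxybenzaldehyde | O=Cc1ccc(O)cc1O | starting material
2 | 3-methylbut-2-enal (prenal) | CC(C)=CC=O | starting material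
3 | 7-hydroxy-2,2-dimethyl-2H-chromene-6-carbaldehyde | CC1(C)C=Cc2cc(C=O)c(O)cc2O1 | intermediate
4 | chloromethyl methyl ether (MOMCl) | ClCOC | starting material (reagent)
5 | 7-(methoxymethoxy)-2,2-dimethyl-2H-chromene-6-carbaldehyde | CC1(C)C=Cc2cc(C=O)c(OCOC)cc2O1 | intermediate
6 | 2,4,6-trihydroxyacetophenone | CC(=O)c1c(O)cc(O)cc1O | starting material
7 | 2',6'-dihydroxy-4'-(methoxymethoxy)acetophenone | CC(=O)c1c(O)cc(OCOC)cc1O | intermediate
8 | prenyl bromide | CC(C)=CCBr | starting material (reagent)
9 | 1-[2,6-dihydroxy-4-(methoxymethoxy)-3-prenylphenyl]ethanone | CC(=O)c1c(O)c(CC=C(C)C)c(OCOC)cc1O | intermediate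
10 | (E)-chalcone | CC(C)=CCc1c(OCOC)cc(O)c(C(=O)/C=C/c2cc3C=CC(C)(C)Oc3cc2OCOC)c1O | intermediate
11 | N-[3,5-bis(CF3)phenyl]-3,3-dimethyl-2-{[tris(4-MeO-phenyl)-λ5-phosphanylidene]amino}butanamide | COc1ccc(cc1)P(=NC(C(C)(C)C)C(=O)Nc1cc(cc(c1)C(F)(F)F)C(F)(F)F)(c1ccc(OC)cc1)c1ccc(OC)cc1 | starting material (organocatalyst; one enantiomer, stereochemistry not shown)
12 | (2S)-bis-MOM flavanone | CC(C)=CCc1c(OCOC)cc2c(c1O)C(=O)C[C@@H](c1cc3c(cc1OCOC)OC(C)(C)C=C3)O2 | intermediate
13 | target | CC(C)=CCc1c(O)cc2c(c1O)C(=O)C[C@@H](c1cc3c(cc1O)OC(C)(C)C=C3)O2 | target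

Atom check: **5** (C14H16O4) + **9** (C15H20O5) – H2O gives **10** (C29H34O8). **10** isomerises to **12**. Loss of two C2H4O (two MOM groups replaced by H) gives **13** (C25H26O6), matching the target. The C2 configuration in **12** and **13** is written identically to the target SMILES and is (S).

## Totals
- Total steps: 7.
- Longest linear sequence: 5 steps (1 → 3 → 5 → 6 → 7, or equivalently 6 → 7 → 9 → 10 → 12 → 13 in compound terms, i.e. steps 3 → 4 → 5 → 6 → 7).

## Three steps most likely to fail
1. **Step 6 (proposed new step):** regioselectivity (6- versus 8-prenyl) or ee may be poor, and the 5-hydroxyflavanone can racemise by retro-oxa-Michael under the basic catalyst. Fallback: cyclise **10** racemically (NaOAc, EtOH, 80 °C), separate the regioisomers by chromatography, and obtain the (S)-enantiomer by preparative chiral-stationary-phase HPLC. Both operations are known chemistry.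
2. **Step 4:** O-prenylation, di-prenylation and low C-alkylation yield. Fallback: change the order of events. C-prenylate phloroglucinol, then do a Houben–Hoesch acetylation (MeCN, ZnCl2, HCl) to give 3'-prenyl-phloroacetophenone, followed by selective 4'-MOM protection.
3. **Step 7:** acid could racemise C2 or degrade the chromene or prenyl group. Fallback: carry allyl ethers instead of MOM ethers (allyl bromide/K2CO3 in steps 2 and 3) and remove them at the end with Pd(PPh3)4/morpholine at rt, which avoids Brønsted acid.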